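**Plan**

Retrosynthesis: the free phenol and the C2=C3 double bond are traced back to the MOM-protected 3-hydroxy-2,3-dihydrobenzofuran 13. The cuts then follow in this order: C2–C3, O1–C2, the biaryl bond C6–C1', and C3–C3a. Finally the oxygen on C7a is traced to a formyl group.
Enabling feature: in the furan ring, C3 carries the methyl group and sits on C3a, so it is the carbonyl carbon of an aryl methyl ketone in disguise. C2 carries both O1 and the CH2CO2Me arm, which is the substitution pattern of the β-carbon of a β-aryloxyacrylate. Joining C2 to C3 is therefore a ketyl–acrylate coupling.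
Forward: the central benzene ring is bought and dressed (Br, OMe, OH, acetyl), and the phenolic ring is attached by Suzuki coupling. O1–C2 is then made by oxa-Michael addition, and the furan ring closes last through C2–C3.
Stereochemistry: the target has no stereocentre. C2 and C3 of 13 arise racemic, with OH trans to the arm, from a samarium-chelated transition state, and both disappear on aromatisation. The E geometry of 12 comes from the amine-catalysed addition.

Key step: step 7

Assumption: the pendant phenol travels as its methoxymethyl (MOM) ether (boronic acid 9 is taken as a catalogue compound), so one acidic operation at the end both aromatises the furan and frees the phenol; 13 is racemic and is drawn as one enantiomer.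

**Step 1**
Reactants: 1 2-hydroxy-5-methoxybenzaldehyde
Product: 2 3-bromo-2-hydroxy-5-methoxybenzaldehyde
Conditions: Br2, NaOAc, AcOH, rt
Reagents that add atoms: bromine, BrBr
Why: Electrophilic aromatic bromination is steered by the free phenol, whose para position holds OMe and one ortho position holds CHO, so bromine should enter at the remaining ortho carbon C3.

**Step 2**
Reactants: 2 3-bromo-2-hydroxy-5-methoxybenzaldehyde
Product: 3 3-bromo-2,5-dimethoxybenzaldehyde
Conditions: MeI, K2CO3, DMF, rt
Reagents that add atoms: iodomethane, CI
Why: Williamson O-methylation of the acidic salicylaldehyde phenol, the only site in 2 that carbonate and MeI can alkylate.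

**Step 3**
Reactants: 3 3-bromo-2,5-dimethoxybenzaldehyde
Product: 5 3-bromo-2,5-dimethoxyphenol, via aryl formate 4 (not isolated)
Conditions: mCPBA, CH2Cl2, rt; then K2CO3 (cat.), MeOH, rt
Reagents that add atoms: 3-chloroperoxybenzoic acid (mCPBA), O=C(OO)c1cccc(Cl)c1
Why: Baeyer–Villiger oxidation of the aldehyde (the peracid form of the Dakin reaction), in which the ortho-methoxy aryl group migrates in preference to hydride, followed by methanolysis of the labile formate.

**Step 4**
Reactants: 5 3-bromo-2,5-dimethoxyphenol
Product: 8 1-(4-bromo-2-hydroxy-3,6-dimethoxyphenyl)ethan-1-one, via aryl acetate 6 (not isolated), via difluoroboron chelate 7 (not isolated)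
Conditions: Ac2O, BF3·OEt2, 85 °C; then H2O–EtOH, reflux
Reagents that add atoms: acetic anhydride, CC(=O)OC(C)=O
Why: O-acetylation and BF3-promoted Fries rearrangement in one flask should deliver the acetyl group to C6 of 5, the only open position ortho to oxygen, because the rival C4 is wedged between Br and OMe and only ortho acylation gives the six-membered O–B–O chelate 7 as a thermodynamic sink, which water then cleaves; running this step before the biaryl coupling keeps the acid-labile pendant ring away from the Lewis acid.

**Step 5**
Reactants: 8 1-(4-bromo-2-hydroxy-3,6-dimethoxyphenyl)ethan-1-one; 9 [4-(methoxymethoxy)phenyl]boronic acid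
Product: 10 1-[3-hydroxy-2,5-dimethoxy-4'-(methoxymethoxy)-[1,1'-biphenyl]-4-yl]ethan-1-one
Conditions: Pd(PPh3)4 (5 mol %), K2CO3, 1,4-dioxane–H2O, 90 °C
Reagents that add atoms: none
Why: Suzuki–Miyaura coupling, in which the C–Br bond para to the acetyl group is activated for oxidative addition to zerovalent palladium and the phenolate, ketone and MOM acetal tolerate aqueous carbonate.

**Step 6**
Reactants: 10 1-[3-hydroxy-2,5-dimethoxy-4'-(methoxymethoxy)-[1,1'-biphenyl]-4-yl]ethan-1-one; 11 methyl propiolate
Product: 12 methyl (E)-3-{[4-acetyl-2,5-dimethoxy-4'-(methoxymethoxy)-[1,1'-biphenyl]-3-yl]oxy}prop-2-enoate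
Conditions: DABCO (20 mol %), CH2Cl2, 0 °C → rt
Reagents that add atoms: none
Why: Amine-catalysed oxa-Michael addition of a phenol to an alkynoate, in which DABCO adds to 11, the zwitterion deprotonates the phenol, and phenoxide addition with loss of DABCO gives the more stable E-β-aryloxyacrylate, the amine being too weak a base to enolise the methyl ketone.

**Step 7**
Reactants: 12 methyl (E)-3-{[4-acetyl-2,5-dimethoxy-4'-(methoxymethoxy)-[1,1'-biphenyl]-3-yl]oxy}prop-2-enoate
Product: 13 methyl 2-{(2S*,3R*)-3-hydroxy-4,7-dimethoxy-6-[4-(methoxymethoxy)phenyl]-3-methyl-2,3-dihydro-1-benzofuran-2-yl}acetate (racemic, C3–OH trans to the C2 CH2CO2Me arm)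
Conditions: SmI2 (3 equiv), MeOH (10 equiv), THF, 0 °C, 12 added slowly; aq. NaHCO3
Reagents that add atoms: none
Why: SmI2 transfers one electron to the acetyl carbonyl of 12, the samarium ketyl carbon attacks the oxygen-bearing β-carbon of the acrylate to make C2–C3, a second equivalent of SmI2 reduces the resulting α-ester radical to a trivalent-samarium enolate, and methanol protonates both this enolate and the C3 alkoxide. The closest known reaction type is the SmI2–MeOH reductive cyclisation of aldehydes and methyl ketones onto β-alkoxyacrylates, the standard entry to cyclic ethers with a 3-hydroxy group and a 2-CH2CO2R arm; here the tether is the C3a–C7a edge of an arene and the ether oxygen is phenolic. The one new ring, O1–C2–C3–C3a–C7a, closes 5-exo-trig, with the acrylate α-carbon left outside the ring. C2 and C3 are set in the same event: samarium bound to the ketyl oxygen also binds the ester carbonyl of the E-acrylate, and this chelate, reinforced by the usual anti preference of ketyl oxygen and developing radical centre, places the C3 hydroxyl trans to the C2 arm, in racemic form. The step needs β- rather than α-attack, secured by the polarity match of the nucleophilic ketyl with the acrylate and by 5-exo over 6-endo geometry, and it needs ring closure to outrun pinacol coupling and simple ketone reduction, secured by the ortho placement of the two partners and by slow addition of 12 to excess SmI2. A large excess of methanol is present to quench the enolate faster than β-elimination of the aryloxide could reopen the ring, and the MOM acetal, the aryl methyl ethers and the ester are not reduced under these conditions.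

**Step 8**
Reactants: 13 methyl 2-{(2S*,3R*)-3-hydroxy-4,7-dimethoxy-6-[4-(methoxymethoxy)phenyl]-3-methyl-2,3-dihydro-1-benzofuran-2-yl}acetate
Product: 15 phenylcandilide B, via O-methoxymethyl benzofuran 14 (not isolated)
Conditions: HCl (1.25 M in MeOH), 50 °C
Reagents that add atoms: none
Why: Acid-catalysed E1 dehydration of the tertiary benzylic alcohol (cation at C3 stabilised by O1, the C4 methoxy group and the para aryl group) aromatises the furan from either C2/C3 relative configuration, and the same acid then cleaves the aryl MOM acetal by exchange with methanol, a solvent in which the methyl ester can only exchange with itself.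

**Compound list**

1 | 2-hydroxy-5-methoxybenzaldehyde | COc1ccc(O)c(C=O)c1 | starting material
2 | 3-bromo-2-hydroxy-5-methoxybenzaldehyde | COc1cc(Br)c(O)c(C=O)c1 | intermediate
3 | 3-bromo-2,5-dimethoxybenzaldehyde | COc1cc(Br)c(OC)c(C=O)c1 | intermediate
4 | 3-bromo-2,5-dimethoxyphenyl formate | COc1cc(Br)c(OC)c(OC=O)c1 | intermediate
5 | 3-bromo-2,5-dimethoxyphenol | COc1cc(O)c(OC)c(Br)c1 | intermediate
6 | 3-bromo-2,5-dimethoxyphenyl acetate | COc1cc(Br)c(OC)c(OC(C)=O)c1 | intermediate
7 | difluoroboron chelate of 8 (six-membered ring through the phenolate oxygen, BF2 and the acetyl oxygen) | CC1=[O+][B-](F)(F)Oc2c(OC)c(Br)cc(OC)c12 | intermediate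
8 | 1-(4-bromo-2-hydroxy-3,6-dimethoxyphenyl)ethan-1-one | CC(=O)c1c(OC)cc(Br)c(OC)c1O | intermediate
9 | [4-(methoxymethoxy)phenyl]boronic acid | COCOc1ccc(B(O)O)cc1 | starting material
10 | 1-[3-hydroxy-2,5-dimethoxy-4'-(methoxymethoxy)-[1,1'-biphenyl]-4-yl]ethan-1-one | CC(=O)c1c(OC)cc(-c2ccc(OCOC)cc2)c(OC)c1O | intermediate
11 | methyl propiolate | C#CC(=O)OC | starting material
12 | methyl (E)-3-{[4-acetyl-2,5-dimethoxy-4'-(methoxymethoxy)-[1,1'-biphenyl]-3-yl]oxy}prop-2-enoate | CC(=O)c1c(OC)cc(-c2ccc(OCOC)cc2)c(OC)c1O/C=C/C(=O)OC | intermediate
13 | methyl 2-{(2S*,3R*)-3-hydroxy-4,7-dimethoxy-6-[4-(methoxymethoxy)phenyl]-3-methyl-2,3-dihydro-1-benzofuran-2-yl}acetate, racemic, OH trans to the acetate arm | COC(=O)C[C@@H]1Oc2c(OC)c(-c3ccc(OCOC)cc3)cc(OC)c2[C@@]1(C)O | intermediate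
14 | methyl 2-{4,7-dimethoxy-6-[4-(methoxymethoxy)phenyl]-3-methyl-1-benzofuran-2-yl}acetate | COC(=O)Cc1oc2c(OC)c(-c3ccc(OCOC)cc3)cc(OC)c2c1C | intermediate
15 | phenylcandilide B, methyl 2-[6-(4-hydroxyphenyl)-4,7-dimethoxy-3-methyl-1-benzofuran-2-yl]acetate | COC(=O)Cc1oc2c(OC)c(-c3ccc(O)cc3)cc(OC)c2c1C | target

**Step count**

Total step count: 8.
Longest linear sequence: 8 steps (1 → 15).

**Steps most likely to fail**

Step 7. The samarium enolate may lose the aryloxide by β-elimination and reopen the ring. The hindered, twisted aryl ketone may also undergo pinacol coupling or plain reduction instead of cyclising.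

The fallback sets out from 10 and closes the same C2–C3 bond by polar chemistry. O-Alkylation with methyl bromoacetate (K2CO3, acetone, reflux) should give methyl 2-{[4-acetyl-2,5-dimethoxy-4'-(methoxymethoxy)-[1,1'-biphenyl]-3-yl]oxy}acetate F1. NaOMe in MeOH closes it by intramolecular aldol condensation to methyl 4,7-dimethoxy-6-[4-(methoxymethoxy)phenyl]-3-methyl-1-benzofuran-2-carboxylate F2. An Arndt–Eistert homologation then adds the missing carbon. LiOH in THF–H2O gives the benzofuran-2-carboxylic acid F3. 1-Chloro-N,N,2-trimethylprop-1-en-1-amine in CH2Cl2 converts it under neutral, MOM-safe conditions into the acid chloride F4. Diazomethane with Et3N gives the diazoketone F5. Wolff rearrangement (PhCO2Ag, Et3N, MeOH) comes back to the route at 14, which the conditions of step 8 carry to 15.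

Step 4. The acetyl group may be transferred to C4 (para to oxygen) instead of C6, or the Lewis acid may remove a methyl ether next to the new carbonyl group.

The fallback sets out from 5 and builds the ketone in oxidation-level steps. Casnati–Skattebøl formylation (MgCl2, Et3N, paraformaldehyde, MeCN, reflux) delivers carbon only ortho to the magnesium phenoxide and should give 4-bromo-2-hydroxy-3,6-dimethoxybenzaldehyde F6. MeMgBr (2.2 equiv, THF, 0 °C) gives racemic 1-(4-bromo-2-hydroxy-3,6-dimethoxyphenyl)ethan-1-ol F7. MnO2 in CH2Cl2 oxidises the benzylic alcohol and comes back to the route at 8.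

Step 6. Conjugate addition may be sluggish because the phenol is hydrogen-bonded to the acetyl group and flanked on both sides. Amine-induced oligomerisation of the propiolate could then take over.

The fallback sets out from 10 and replaces catalytic addition to an alkyne by substitution with a preformed phenoxide. NaH (1 equiv, DMF, 0 °C) generates the sodium phenoxide. This reacts with methyl (E)-3-chloroacrylate F8 (Fischer esterification of commercial trans-3-chloroacrylic acid) by addition–elimination at the vinylic carbon with retention of the E geometry, and comes back to the route at 12.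

**Further compounds**

F1 | step 7 | methyl 2-{[4-acetyl-2,5-dimethoxy-4'-(methoxymethoxy)-[1,1'-biphenyl]-3-yl]oxy}acetate | CC(=O)c1c(OC)cc(-c2ccc(OCOC)cc2)c(OC)c1OCC(=O)OC
F2 | step 7 | methyl 4,7-dimethoxy-6-[4-(methoxymethoxy)phenyl]-3-methyl-1-benzofuran-2-carboxylate | COC(=O)c1oc2c(OC)c(-c3ccc(OCOC)cc3)cc(OC)c2c1C
F3 | step 7 | 4,7-dimethoxy-6-[4-(methoxymethoxy)phenyl]-3-methyl-1-benzofuran-2-carboxylic acid | OC(=O)c1oc2c(OC)c(-c3ccc(OCOC)cc3)cc(OC)c2c1C
F4 | step 7 | 4,7-dimethoxy-6-[4-(methoxymethoxy)phenyl]-3-methyl-1-benzofuran-2-carbonyl chloride | ClC(=O)c1oc2c(OC)c(-c3ccc(OCOC)cc3)cc(OC)c2c1C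
F5 | step 7 | 2-diazo-1-{4,7-dimethoxy-6-[4-(methoxymethoxy)phenyl]-3-methyl-1-benzofuran-2-yl}ethan-1-one | [N-]=[N+]=CC(=O)c1oc2c(OC)c(-c3ccc(OCOC)cc3)cc(OC)c2c1C
F6 | step 4 | 4-bromo-2-hydroxy-3,6-dimethoxybenzaldehyde | O=Cc1c(OC)cc(Br)c(OC)c1O
F7 | step 4 | 1-(4-bromo-2-hydroxy-3,6-dimethoxyphenyl)ethan-1-ol (racemic) | CC(O)c1c(OC)cc(Br)c(OC)c1O
F8 | step 6 | methyl (E)-3-chloroacrylate | COC(=O)/C=C/Cl
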